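## The problem

Compound 24 is a linear tridepside. Three 6-methylbenzoate rings (C, B, A) are joined by two aryl ester bonds, each running from a doubly ortho-substituted benzoyl carbon to O-4 of the next ring, and the chain ends in the free salicylic acid of ring A. The molecule has no stereocentre, so nothing can or must be controlled in space; the task is one of regiochemistry: which phenol is acylated, and how ring C receives its six substituents. Rings B and A are ordinary orsellinate units whose 2-hydroxyl is tied up by a hydrogen bond to the neighbouring carbonyl, which leaves the 4-hydroxyl as the only readily acylated oxygen. Ring C is the hard part: a hexasubstituted benzene (C1 acyl, C2 OH, C3 H, C4 OH, C5 OH, C6 CH3) that is not reached cleanly by electrophilic substitution of an orsellinate. As a 1,2,4-trioxygenated arene it is also oxidised to a quinone by air once base is present. The depside esters do not survive hydroxide, alkoxide or amines (hydrolysis, transacylation), and the electron-rich salicylic acids decarboxylate on heating, so the last unmasking steps have to be hydrogenolytic or Lewis acidic and cold. The feature that opens a ring-expansion route is the oxygen pattern of ring C: O-2 and O-5 are para, the third oxygen sits on C4 next to C5, and C3 carries the only hydrogen. This is the pattern of the hydroquinone formed when a 4-alkenyl-4-hydroxy-3-alkoxycyclobutenone opens and recloses, with C2–C5 coming from the four-membered ring and C6 (methyl) and C1 (carboxyl) from the alkene.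

## Retrosynthesis

**Unmasking (24 ⇐ 23 ⇐ 22).** The last bond cut is the O–isopropyl bond at O-4 of ring C, giving 23; before that, two benzyl ethers and the benzyl ester of 22 are removed together. The isopropyl group is the alkoxy group of the squarate and is carried from the first step of the ring C synthesis. Exchanging it earlier would require a Lewis acid at a stage where benzyl ethers or the tert-butyl ester would also fall. Hydrogenolysis first and boron trichloride second makes each intermediate a single defined compound. The forward steps must leave the two aryl esters untouched.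

**Ring B–ring A ester (22 ⇐ 18 + 20).** The ester C–O bond between the ring B carbonyl and O-4 of ring A is cut. Cutting here rather than first assembling a B–A phenol lets ring A enter as benzyl orsellinate 20, one step from orsellinic acid 19, with its chelated 2-hydroxyl left free. The forward acylation must take place only at the 4-hydroxyl of 20 and must not let hydroxy acid 18 condense with itself.

**Ring C–ring B ester and the latent carboxyl (18 ⇐ 17 ⇐ 14 + 15).** The carboxyl of ring B is traced back to the formyl group of 17, and the ester bond between the ring C carbonyl and O-4 of ring B is then cut to acid 14 and aldehyde 15. An aldehyde cannot be activated while the ring C acid is, so ring B needs no carboxyl protecting group and no orthogonal phenol protection. The forward steps require 4-O-selective acylation of 15 and a chlorite oxidation that spares electron-rich rings.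

**Adjusting ring C (14 ⇐ 13 ⇐ 12).** The tert-butyl ester and the two benzyl ethers are removed in the retrosynthetic sense to expose hydroquinone 12. Benzyl is chosen for the two hydroquinone oxygens because it goes on under mild carbonate conditions and comes off in the same hydrogenolysis as the ring A ester.

**Ring C by ring expansion (12 ⇐ 9).** The C1–C2 bond of ring C is cut and the C2/C5 pair is folded back into a cyclobutenone, giving 9. Against hydroxylation of a preformed orsellinate, this cut fixes all six substituents by connectivity: the C3 hydrogen, the C4 alkoxy group, and the para oxygens all come from the four-membered ring. Compound 9 has no aromatic ring and only one, inconsequential, stereocentre. The forward reaction needs outward rotation of the hydroxyl during ring opening and closure onto the ester-bearing alkene carbon.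

**Cyclobutenone assembly (9 ⇐ 7 + 4; 7 ⇐ 5).** The bond between the carbinol carbon (future C5) and the alkene carbon (future C6) is cut to dione 7 and alkenyl iodide 4, which acts through its magnesium derivative 8. Dione 7 comes from diisopropyl squarate 5 by reduction and loss of isopropanol; this is where the future C3 hydrogen is installed. The forward addition must occur at the ketone-like carbonyl of 7, and the alkene geometry of 4 must be retained.

**Alkenyl iodide (4 ⇐ 3 ⇐ 2 ⇐ 1).** The C–I bond is traced to a C–Sn bond and that to the alkyne of 2, made from but-2-ynoic acid 1. The E geometry (metal trans to the ester) is essential: it prevents lactonisation of the adduct onto the ester and puts hydrogen, not the ester, inside the closing ring. A kinetic syn-stannylcupration delivers exactly this isomer.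

## Roads not taken

**Alternative 1:** Ring A is cut at C1–C6 and C2–C3. In the forward direction the 6-methyl-2-pyron-4-yl ester A2 of a benzylated rings C–B acid would undergo a [4+2] cycloaddition with benzyl 3-(benzyloxy)prop-2-ynoate A3, and loss of carbon dioxide from the bicyclic adduct would give the fully benzylated tridepside A1.
- Merits: the route is convergent, and A1 carries only benzyl groups, so one hydrogenolysis would finish the synthesis. This endgame is cleaner than the two-stage unmasking of the chosen plan.
- Weak points: the key event is spent on ring A, which is available as 19, while the trioxygenated ring C still has to be made by some other method. Pyrone–alkyne cycloadditions need high temperatures. Under such conditions the enol ester of A2 is an acyl donor, and the benzyl ynol ether A3 is prone to sigmatropic rearrangement to a ketene. The orientation of a push–pull alkyne towards a 4-acyloxypyrone is also not assured.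
- Comparison: against the single-step deprotection, the chosen plan builds only the ring that cannot be bought and fixes its pattern by connectivity.

**Alternative 2:** Ring B is cut at C1–C2 and C5–C6. The but-2-ynoate A5 of the ring A phenol and 1-methoxy-1,3-bis(trimethylsilyloxy)buta-1,3-diene A6 would combine in a Diels–Alder reaction, and loss of methoxytrimethylsilane followed by enolisation would give the rings B–A didepside A4.
- Merits: the orientation of this diene towards alkynoates is reliable, and A4 arrives with its 4-hydroxyl free for the next acylation. For the B–A portion this is at least as short as the handling of ring B in the chosen plan.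
- Weak points: it again makes a ring that is commercial (as 15 or 19). A5 is an activated aryl ester facing a silyl ketene acetal, so acyl transfer can compete with cycloaddition. Ring C is not addressed at all and would need the chemistry of the chosen plan anyway.
- Comparison: the chosen plan matches it by bringing ring B in through one acylation of 15 and one oxidation, and puts its effort where the structural difficulty is.

**Alternative 3:** Ring C is cut at C1–C6 in the biomimetic sense. The aryl 6-(benzyloxy)-3,5,7-trioxooctanoate A8 of a benzylated B–A phenol would undergo aldol condensation of C2 onto the C7 ketone and dehydration, giving the tridepside A7 with ring C as its 5-benzyl ether.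
- Merits: ring C forms last on the intact depside. No cryogenic organometallic step and no tin are needed, and a single hydrogenolysis completes the synthesis. In step economy after the key step it is better than the chosen plan.
- Weak points: A8 is an aryl ester of a 3,5-diketo acid. The C5 enol oxygen can attack the ester and expel the B–A phenoxide to give a 4-hydroxy-2-pyrone. The C8 methyl can aldolise onto C3 to give an isomeric resorcinol. Building the trioxo chain needs polyanion chemistry on a base-sensitive aryl ester.
- Comparison: the chosen plan is longer, but the ring C substitution pattern is fixed by the connectivity of the four-membered ring with no competing mode of closure.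

Key step: step 6

Assumptions: 9 is used as the racemate, since its only stereocentre is erased in step 6 and the target is achiral. 2,4-Dihydroxy-6-methylbenzaldehyde 15 is taken as a commercial building block alongside 1, 5 and 19.

## Route

Step 1
Reactants: 1 but-2-ynoic acid
Product: 2 tert-butyl but-2-ynoate
Conditions: isobutene, H2SO4 (cat.), CH2Cl2, sealed vessel, rt
Reagents that add atoms: isobutene (2-methylpropene), CC(C)=C
Why: Acid-catalysed addition of the carboxylic acid to isobutene (tert-butyl esterification); the tert-butyl ester is chosen because it resists the organomagnesium of step 5 and is later cleaved by acid without touching benzyl or isopropyl ethers.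

Step 2
Reactants: 2 tert-butyl but-2-ynoate
Product: 3 tert-butyl (E)-3-(tributylstannyl)but-2-enoate
Conditions: Bu3SnH, LiN(iPr)2, THF, −40 °C; CuBr·SMe2, −78 °C; then 2, MeOH, −78 °C
Reagents that add atoms: tributyltin hydride, CCCC[SnH](CCCC)CCCC
Why: Stannylcupration of an ynoate: the tin–copper bond adds syn with tin at the β-carbon, and methanol protonates the α-copper intermediate at −78 °C before it can equilibrate, so tin ends trans to the ester (E).

Step 3
Reactants: 3 tert-butyl (E)-3-(tributylstannyl)but-2-enoate
Product: 4 tert-butyl (E)-3-iodobut-2-enoate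
Conditions: I2, CH2Cl2, 0 °C
Reagents that add atoms: iodine, II
Why: Iododestannylation, an electrophilic ipso substitution at the alkenyl carbon that proceeds with retention of the double-bond geometry.

Step 4
Reactants: 5 diisopropyl squarate
Product: 7 3-isopropoxycyclobut-3-ene-1,2-dione, via hydroxycyclobutenone 6 (not isolated)
Conditions: LiAlH(OtBu)3, THF, −20 °C; then conc. HCl (cat.), CH2Cl2, rt
Reagents that add atoms: water, O
Why: The bulky hydride reduces one carbonyl of the squarate (1,2-reduction) to 6; acid then ionises the allylic hydroxyl, water adds at the alkoxy-bearing end of the cation and isopropanol is lost, which transposes the carbonyl and leaves the ring hydrogen that becomes H-3 of ring C.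

Step 5
Reactants: 4 tert-butyl (E)-3-iodobut-2-enoate; 7 3-isopropoxycyclobut-3-ene-1,2-dione
Product: 9 tert-butyl (E)-3-(1-hydroxy-2-isopropoxy-4-oxocyclobut-2-en-1-yl)but-2-enoate (racemic), via alkenylmagnesium chloride 8 (not isolated)
Conditions: 4, iPrMgCl·LiCl, THF, −78 °C; then 7, −78 → −40 °C; aq. NH4Cl
Reagents that add atoms: none
Why: Iodine–magnesium exchange on an activated alkenyl iodide is fast at −78 °C and retains geometry, and the tert-butyl ester tolerates the reagent at this temperature. 1,2-Addition then takes the carbonyl next to the alkoxy-bearing carbon of 7, because the other carbonyl is deactivated as a vinylogous ester. The new carbinol stereocentre is formed racemic and is not needed.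

Step 6
Reactants: 9 tert-butyl (E)-3-(1-hydroxy-2-isopropoxy-4-oxocyclobut-2-en-1-yl)but-2-enoate
Product: 12 tert-butyl 2,5-dihydroxy-4-isopropoxy-6-methylbenzoate, via dienylketene 10 (not isolated), via cyclohexadienone tautomer 11 (not isolated)
Conditions: toluene (degassed), 110 °C, Ar
Reagents that add atoms: none
Why: Heating causes conrotatory 4π electrocyclic opening of the cyclobutenone, breaking the bond between the carbonyl carbon and the carbinol carbon to give dienylketene 10. The hydroxyl, as the donor substituent, rotates outward, so the butenoate arm turns inward and lies cis to the ketene. A thermal disrotatory 6π electrocyclisation then joins the ketene carbon to the ester-bearing alkene carbon (the C2–C1 bond of ring C) and closes the six-membered ring as cyclohexadienone 11; the E alkene places hydrogen rather than the ester on the inside of the closing ring. The C1–H of 11 lies between ketone and ester, so enolisation to hydroquinone 12 is immediate. The closest known reaction type is the thermal ring expansion of 4-alkenyl- and 4-aryl-4-hydroxycyclobutenones to hydroquinones (Moore rearrangement). No stereocentre is created: the carbinol centre of 9 and the transient sp3 carbon of 11 both become sp2. The only selectivity required is the torquoselectivity of the ring opening, secured by the free hydroxyl; the positions of H-3, the 4-isopropoxy group, the para oxygens, the methyl and the ester are fixed by the connectivity of 9. Oxygen is excluded so that the hydroquinone is not oxidised to the quinone.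

Step 7
Reactants: 12 tert-butyl 2,5-dihydroxy-4-isopropoxy-6-methylbenzoate
Product: 13 tert-butyl 2,5-bis(benzyloxy)-4-isopropoxy-6-methylbenzoate
Conditions: BnBr, K2CO3, Bu4NI (cat.), DMF (degassed), 50 °C, Ar
Reagents that add atoms: benzyl bromide, BrCc1ccccc1
Why: Williamson ether synthesis on both phenols; warm DMF with iodide catalysis overcomes the chelation of the 2-hydroxyl and the crowding of the 5-hydroxyl, and exclusion of air prevents oxidation of the hydroquinone dianion.

Step 8
Reactants: 13 tert-butyl 2,5-bis(benzyloxy)-4-isopropoxy-6-methylbenzoate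
Product: 14 2,5-bis(benzyloxy)-4-isopropoxy-6-methylbenzoic acid
Conditions: CF3CO2H, CH2Cl2, 0 °C → rt
Reagents that add atoms: none
Why: Acidolysis of the tert-butyl ester through the tert-butyl cation (lost as isobutene); aryl benzyl and isopropyl ethers are stable to trifluoroacetic acid at room temperature, and the hindered acid is freed without base.

Step 9
Reactants: 14 2,5-bis(benzyloxy)-4-isopropoxy-6-methylbenzoic acid; 15 2,4-dihydroxy-6-methylbenzaldehyde
Product: 17 4-formyl-3-hydroxy-5-methylphenyl 2,5-bis(benzyloxy)-4-isopropoxy-6-methylbenzoate, via mixed trifluoroacetic anhydride 16 (not isolated)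
Conditions: (CF3CO)2O, toluene–CH2Cl2, 0 °C → rt
Reagents that add atoms: none
Why: Trifluoroacetic anhydride-mediated esterification, the classical depside coupling: the mixed anhydride of the hindered, electron-rich acid is reactive enough to acylate a phenol. In 15 only the 4-hydroxyl reacts, because the 2-hydroxyl is chelated to the formyl group.

Step 10
Reactants: 17 4-formyl-3-hydroxy-5-methylphenyl 2,5-bis(benzyloxy)-4-isopropoxy-6-methylbenzoate
Product: 18 4-{[2,5-bis(benzyloxy)-4-isopropoxy-6-methylbenzoyl]oxy}-2-hydroxy-6-methylbenzoic acid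
Conditions: NaClO2, H2NSO3H, THF–H2O, 0 °C → rt
Reagents that add atoms: sodium chlorite, [Na+].[O-]Cl=O
Why: Chlorite oxidation of the aldehyde to the acid (Lindgren–Pinnick oxidation); sulfamic acid scavenges the hypochlorous acid formed, so the electron-rich rings are not chlorinated, and the weakly acidic medium leaves the aryl ester intact.

Step 11
Reactants: 19 orsellinic acid (2,4-dihydroxy-6-methylbenzoic acid)
Product: 20 benzyl 2,4-dihydroxy-6-methylbenzoate
Conditions: BnBr, KHCO3, DMF, rt
Reagents that add atoms: benzyl bromide, BrCc1ccccc1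
Why: Carboxylate O-alkylation; hydrogen carbonate deprotonates only the carboxylic acid, so the phenols stay free, and room temperature avoids decarboxylation.

Step 12
Reactants: 18 4-{[2,5-bis(benzyloxy)-4-isopropoxy-6-methylbenzoyl]oxy}-2-hydroxy-6-methylbenzoic acid; 20 benzyl 2,4-dihydroxy-6-methylbenzoate
Product: 22 benzyl 4-[(4-{[2,5-bis(benzyloxy)-4-isopropoxy-6-methylbenzoyl]oxy}-2-hydroxy-6-methylbenzoyl)oxy]-2-hydroxy-6-methylbenzoate, via mixed trifluoroacetic anhydride 21 (not isolated)
Conditions: (CF3CO)2O, toluene, 0 °C → rt
Reagents that add atoms: none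
Why: The same trifluoroacetic anhydride-mediated depside esterification; the 2-hydroxyls of 18 and 20 are chelated to their ortho carbonyls and poorly nucleophilic, so the mixed anhydride is taken by the 4-hydroxyl of 20.

Step 13
Reactants: 22 benzyl 4-[(4-{[2,5-bis(benzyloxy)-4-isopropoxy-6-methylbenzoyl]oxy}-2-hydroxy-6-methylbenzoyl)oxy]-2-hydroxy-6-methylbenzoate
Product: 23 4-({4-[(2,5-dihydroxy-4-isopropoxy-6-methylbenzoyl)oxy]-2-hydroxy-6-methylbenzoyl}oxy)-2-hydroxy-6-methylbenzoic acid
Conditions: H2 (1 atm), 10% Pd/C, EtOAc–THF, rt
Reagents that add atoms: none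
Why: Catalytic hydrogenolysis cleaves the two benzyl ethers and the benzyl ester under neutral conditions, the standard final unmasking of depsides; aryl esters and the isopropyl ether are inert, and the product is kept under argon because ring C is now a free hydroquinone.

Step 14
Reactants: 23 4-({4-[(2,5-dihydroxy-4-isopropoxy-6-methylbenzoyl)oxy]-2-hydroxy-6-methylbenzoyl}oxy)-2-hydroxy-6-methylbenzoic acid
Product: 24 4-({2-hydroxy-6-methyl-4-[(2,4,5-trihydroxy-6-methylbenzoyl)oxy]benzoyl}oxy)-2-hydroxy-6-methylbenzoic acid
Conditions: BCl3 (excess), CH2Cl2, −10 → 0 °C; then H2O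
Reagents that add atoms: none
Why: Lewis acid dealkylation of an aryl isopropyl ether: boron binds the ether oxygen, helped by the borate formed at the neighbouring 5-hydroxyl, and chloride removes the secondary alkyl group. Aryl esters are not cleaved at this temperature, and aqueous work-up hydrolyses the borates to the free phenols.

## Compound list

1 | but-2-ynoic acid | CC#CC(=O)O | starting material
2 | tert-butyl but-2-ynoate | CC#CC(=O)OC(C)(C)C | intermediate
3 | tert-butyl (E)-3-(tributylstannyl)but-2-enoate | CCCC[Sn](CCCC)(CCCC)/C(C)=C/C(=O)OC(C)(C)C | intermediate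
4 | tert-butyl (E)-3-iodobut-2-enoate | C/C(I)=C\C(=O)OC(C)(C)C | intermediate
5 | diisopropyl squarate (3,4-diisopropoxycyclobut-3-ene-1,2-dione) | CC(C)OC1=C(OC(C)C)C(=O)C1=O | starting material
6 | 4-hydroxy-2,3-diisopropoxycyclobut-2-en-1-one (racemic, not isolated) | CC(C)OC1=C(OC(C)C)C(O)C1=O | intermediate
7 | 3-isopropoxycyclobut-3-ene-1,2-dione | CC(C)OC1=CC(=O)C1=O | intermediate
8 | tert-butyl (E)-3-(chloromagnesio)but-2-enoate, LiCl complex (magnesium trans to the ester, not isolated) | C/C([Mg]Cl)=C\C(=O)OC(C)(C)C | intermediate
9 | tert-butyl (E)-3-(1-hydroxy-2-isopropoxy-4-oxocyclobut-2-en-1-yl)but-2-enoate (racemic, one enantiomer drawn) | O=C1C=C(OC(C)C)[C@]1(O)/C(C)=C/C(=O)OC(C)(C)C | intermediate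
10 | tert-butyl (2E,4Z)-4-hydroxy-5-isopropoxy-3-methyl-7-oxohepta-2,4,6-trienoate (dienylketene, not isolated) | O=C=C/C(OC(C)C)=C(/O)\C(C)=C\C(=O)OC(C)(C)C | intermediate
11 | tert-butyl 3-hydroxy-4-isopropoxy-2-methyl-6-oxocyclohexa-2,4-diene-1-carboxylate (racemic, not isolated) | CC1=C(O)C(OC(C)C)=CC(=O)C1C(=O)OC(C)(C)C | intermediate
12 | tert-butyl 2,5-dihydroxy-4-isopropoxy-6-methylbenzoate | Cc1c(O)c(OC(C)C)cc(O)c1C(=O)OC(C)(C)C | intermediate
13 | tert-butyl 2,5-bis(benzyloxy)-4-isopropoxy-6-methylbenzoate | Cc1c(OCc2ccccc2)c(OC(C)C)cc(OCc2ccccc2)c1C(=O)OC(C)(C)C | intermediate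
14 | 2,5-bis(benzyloxy)-4-isopropoxy-6-methylbenzoic acid | Cc1c(OCc2ccccc2)c(OC(C)C)cc(OCc2ccccc2)c1C(=O)O | intermediate
15 | 2,4-dihydroxy-6-methylbenzaldehyde | Cc1cc(O)cc(O)c1C=O | starting material
16 | 2,5-bis(benzyloxy)-4-isopropoxy-6-methylbenzoic trifluoroacetic anhydride (not isolated) | Cc1c(OCc2ccccc2)c(OC(C)C)cc(OCc2ccccc2)c1C(=O)OC(=O)C(F)(F)F | intermediate
17 | 4-formyl-3-hydroxy-5-methylphenyl 2,5-bis(benzyloxy)-4-isopropoxy-6-methylbenzoate | Cc1cc(OC(=O)c2c(OCc3ccccc3)cc(OC(C)C)c(OCc3ccccc3)c2C)cc(O)c1C=O | intermediate
18 | 4-{[2,5-bis(benzyloxy)-4-isopropoxy-6-methylbenzoyl]oxy}-2-hydroxy-6-methylbenzoic acid | Cc1cc(OC(=O)c2c(OCc3ccccc3)cc(OC(C)C)c(OCc3ccccc3)c2C)cc(O)c1C(=O)O | intermediate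
19 | orsellinic acid (2,4-dihydroxy-6-methylbenzoic acid) | Cc1cc(O)cc(O)c1C(=O)O | starting material
20 | benzyl 2,4-dihydroxy-6-methylbenzoate | Cc1cc(O)cc(O)c1C(=O)OCc1ccccc1 | intermediate
21 | mixed trifluoroacetic anhydride of 18 (not isolated) | Cc1cc(OC(=O)c2c(OCc3ccccc3)cc(OC(C)C)c(OCc3ccccc3)c2C)cc(O)c1C(=O)OC(=O)C(F)(F)F | intermediate
22 | benzyl 4-[(4-{[2,5-bis(benzyloxy)-4-isopropoxy-6-methylbenzoyl]oxy}-2-hydroxy-6-methylbenzoyl)oxy]-2-hydroxy-6-methylbenzoate | Cc1cc(OC(=O)c2c(C)cc(OC(=O)c3c(OCc4ccccc4)cc(OC(C)C)c(OCc4ccccc4)c3C)cc2O)cc(O)c1C(=O)OCc1ccccc1 | intermediate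
23 | 4-({4-[(2,5-dihydroxy-4-isopropoxy-6-methylbenzoyl)oxy]-2-hydroxy-6-methylbenzoyl}oxy)-2-hydroxy-6-methylbenzoic acid | Cc1cc(OC(=O)c2c(C)cc(OC(=O)c3c(O)cc(OC(C)C)c(O)c3C)cc2O)cc(O)c1C(=O)O | intermediate
24 | 4-({2-hydroxy-6-methyl-4-[(2,4,5-trihydroxy-6-methylbenzoyl)oxy]benzoyl}oxy)-2-hydroxy-6-methylbenzoic acid | Cc1cc(OC(=O)c2c(C)cc(OC(=O)c3c(O)cc(O)c(O)c3C)cc2O)cc(O)c1C(=O)O | target

## Step count and risks

Total step count: 14. Longest linear sequence: 12 steps (steps 1, 2, 3, 5, 6, 7, 8, 9, 10, 12, 13, 14).

**Step 6 (key step).** The most likely failure is air oxidation of the electron-rich hydroquinone during isolation, which would give mixtures of hydroquinone and quinone. A second risk is incomplete outward rotation of the hydroxyl, which would let the ketene be captured by the hydroxyl as a butenolide. Fallback: starting from 9, the thermolysis is run as before and the crude product is deliberately oxidised with Ag2O to the air-stable quinone tert-butyl 4-isopropoxy-2-methyl-3,6-dioxocyclohexa-1,4-diene-1-carboxylate F1, which can be purified. Reduction of F1 with Na2S2O4 in a two-phase system just before the benzylation returns to the route at 12.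

**Step 5.** The β-magnesiated enoate 8 may condense with its own ester or lose its geometry before it adds, and addition may stray to the vinylogous ester carbonyl of 7. Fallback at the alcohol oxidation level, where the alkenyl metal carries no ester:
- Starting from 4, reduction with iBu2AlH gives (E)-3-iodobut-2-en-1-ol F2, and silylation with tBuMe2SiCl and imidazole gives tert-butyl{[(E)-3-iodobut-2-en-1-yl]oxy}dimethylsilane F3.
- Iodine–lithium exchange with t-BuLi in Et2O at −78 °C gives [(Z)-4-(tert-butyldimethylsilyloxy)but-2-en-2-yl]lithium F4 (lithium trans to the silyloxymethyl group).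
- F4 adds to 7 to give 4-[(E)-4-(tert-butyldimethylsilyloxy)but-2-en-2-yl]-4-hydroxy-3-isopropoxycyclobut-2-en-1-one F5.
- The same thermal ring expansion gives 2-[(tert-butyldimethylsilyloxy)methyl]-5-isopropoxy-3-methylbenzene-1,4-diol F6.
- Benzylation gives [2,5-bis(benzyloxy)-4-isopropoxy-6-methylbenzyloxy](tert-butyl)dimethylsilane F7, and Bu4NF gives [2,5-bis(benzyloxy)-4-isopropoxy-6-methylphenyl]methanol F8.
- MnO2 gives 2,5-bis(benzyloxy)-4-isopropoxy-6-methylbenzaldehyde F9, and chlorite oxidation of F9 returns to the route at 14.

**Step 12.** Activation of hydroxy acid 18 with its 2-hydroxyl free may lead to self-condensation or to acylation at a chelated phenol, lowering the efficiency of the fragment union. Fallback: starting from 17, the chelated hydroxyl is benzylated (BnBr, K2CO3, DMF) to give 4-formyl-3-(benzyloxy)-5-methylphenyl 2,5-bis(benzyloxy)-4-isopropoxy-6-methylbenzoate F10. Chlorite oxidation gives 2-(benzyloxy)-4-{[2,5-bis(benzyloxy)-4-isopropoxy-6-methylbenzoyl]oxy}-6-methylbenzoic acid F11. Coupling with 20 under the same anhydride conditions gives benzyl 4-[(2-(benzyloxy)-4-{[2,5-bis(benzyloxy)-4-isopropoxy-6-methylbenzoyl]oxy}-6-methylbenzoyl)oxy]-2-hydroxy-6-methylbenzoate F12. Hydrogenolysis of F12 removes all four benzyl groups and returns to the route at 23.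

**Step 14.** The polyphenolic acid 23 may be poorly soluble in CH2Cl2, which would make the dealkylation incomplete, and prolonged contact with the Lewis acid may start transacylation of the depside esters. Fallback with the order of unmasking reversed: starting from 22, which is freely soluble, BCl3 with pentamethylbenzene as cation scavenger (CH2Cl2, −78 → 0 °C) removes the isopropyl ether and both benzyl ethers. This gives benzyl 4-({2-hydroxy-6-methyl-4-[(2,4,5-trihydroxy-6-methylbenzoyl)oxy]benzoyl}oxy)-2-hydroxy-6-methylbenzoate F13. Hydrogenolysis of the remaining benzyl ester of F13 over Pd/C arrives at 24.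

## Further compounds

F1 | step 6 | tert-butyl 4-isopropoxy-2-methyl-3,6-dioxocyclohexa-1,4-diene-1-carboxylate | CC1=C(C(=O)OC(C)(C)C)C(=O)C=C(OC(C)C)C1=O
F2 | step 5 | (E)-3-iodobut-2-en-1-ol | C/C(I)=C\CO
F3 | step 5 | tert-butyl{[(E)-3-iodobut-2-en-1-yl]oxy}dimethylsilane | C/C(I)=C\CO[Si](C)(C)C(C)(C)C
F4 | step 5 | [(Z)-4-(tert-butyldimethylsilyloxy)but-2-en-2-yl]lithium | C/C([Li])=C\CO[Si](C)(C)C(C)(C)C
F5 | step 5 | 4-[(E)-4-(tert-butyldimethylsilyloxy)but-2-en-2-yl]-4-hydroxy-3-isopropoxycyclobut-2-en-1-one (racemic) | O=C1C=C(OC(C)C)C1(O)/C(C)=C/CO[Si](C)(C)C(C)(C)C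
F6 | step 5 | 2-[(tert-butyldimethylsilyloxy)methyl]-5-isopropoxy-3-methylbenzene-1,4-diol | Cc1c(O)c(OC(C)C)cc(O)c1CO[Si](C)(C)C(C)(C)C
F7 | step 5 | [2,5-bis(benzyloxy)-4-isopropoxy-6-methylbenzyloxy](tert-butyl)dimethylsilane | Cc1c(OCc2ccccc2)c(OC(C)C)cc(OCc2ccccc2)c1CO[Si](C)(C)C(C)(C)C
F8 | step 5 | [2,5-bis(benzyloxy)-4-isopropoxy-6-methylphenyl]methanol | Cc1c(OCc2ccccc2)c(OC(C)C)cc(OCc2ccccc2)c1CO
F9 | step 5 | 2,5-bis(benzyloxy)-4-isopropoxy-6-methylbenzaldehyde | Cc1c(OCc2ccccc2)c(OC(C)C)cc(OCc2ccccc2)c1C=O
F10 | step 12 | 4-formyl-3-(benzyloxy)-5-methylphenyl 2,5-bis(benzyloxy)-4-isopropoxy-6-methylbenzoate | Cc1cc(OC(=O)c2c(OCc3ccccc3)cc(OC(C)C)c(OCc3ccccc3)c2C)cc(OCc2ccccc2)c1C=O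
F11 | step 12 | 2-(benzyloxy)-4-{[2,5-bis(benzyloxy)-4-isopropoxy-6-methylbenzoyl]oxy}-6-methylbenzoic acid | Cc1cc(OC(=O)c2c(OCc3ccccc3)cc(OC(C)C)c(OCc3ccccc3)c2C)cc(OCc2ccccc2)c1C(=O)O
F12 | step 12 | benzyl 4-[(2-(benzyloxy)-4-{[2,5-bis(benzyloxy)-4-isopropoxy-6-methylbenzoyl]oxy}-6-methylbenzoyl)oxy]-2-hydroxy-6-methylbenzoate | Cc1cc(OC(=O)c2c(C)cc(OC(=O)c3c(OCc4ccccc4)cc(OC(C)C)c(OCc4ccccc4)c3C)cc2OCc2ccccc2)cc(O)c1C(=O)OCc1ccccc1
F13 | step 14 | benzyl 4-({2-hydroxy-6-methyl-4-[(2,4,5-trihydroxy-6-methylbenzoyl)oxy]benzoyl}oxy)-2-hydroxy-6-methylbenzoate | Cc1cc(OC(=O)c2c(C)cc(OC(=O)c3c(O)cc(O)c(O)c3C)cc2O)cc(O)c1C(=O)OCc1ccccc1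
A1 | alternative 1 | benzyl 2-(benzyloxy)-4-[(2-(benzyloxy)-6-methyl-4-{[2,4,5-tris(benzyloxy)-6-methylbenzoyl]oxy}benzoyl)oxy]-6-methylbenzoate | Cc1cc(OC(=O)c2c(C)cc(OC(=O)c3c(OCc4ccccc4)cc(OCc4ccccc4)c(OCc4ccccc4)c3C)cc2OCc2ccccc2)cc(OCc2ccccc2)c1C(=O)OCc1ccccc1
A2 | alternative 1 | 6-methyl-2-oxo-2H-pyran-4-yl 2-(benzyloxy)-6-methyl-4-{[2,4,5-tris(benzyloxy)-6-methylbenzoyl]oxy}benzoate | Cc1cc(OC(=O)c2c(C)cc(OC(=O)c3c(OCc4ccccc4)cc(OCc4ccccc4)c(OCc4ccccc4)c3C)cc2OCc2ccccc2)cc(=O)o1
A3 | alternative 1 | benzyl 3-(benzyloxy)prop-2-ynoate | O=C(OCc1ccccc1)C#COCc1ccccc1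
A4 | alternative 2 | benzyl 4-(2,4-dihydroxy-6-methylbenzoyloxy)-2-hydroxy-6-methylbenzoate | Cc1cc(O)cc(O)c1C(=O)Oc1cc(C)c(C(=O)OCc2ccccc2)c(O)c1
A5 | alternative 2 | benzyl 4-(but-2-ynoyloxy)-2-hydroxy-6-methylbenzoate | CC#CC(=O)Oc1cc(C)c(C(=O)OCc2ccccc2)c(O)c1
A6 | alternative 2 | 1-methoxy-1,3-bis(trimethylsilyloxy)buta-1,3-diene | COC(O[Si](C)(C)C)=CC(=C)O[Si](C)(C)C
A7 | alternative 3 | benzyl 2-(benzyloxy)-4-[(2-(benzyloxy)-4-{[5-(benzyloxy)-2,4-dihydroxy-6-methylbenzoyl]oxy}-6-methylbenzoyl)oxy]-6-methylbenzoate | Cc1c(OCc2ccccc2)c(O)cc(O)c1C(=O)Oc1cc(C)c(C(=O)Oc2cc(C)c(C(=O)OCc3ccccc3)c(OCc3ccccc3)c2)c(OCc2ccccc2)c1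
A8 | alternative 3 | 6-(benzyloxy)-3,5,7-trioxooctanoate ester of the benzyl-protected rings B–A phenol (racemic) | CC(=O)C(OCc1ccccc1)C(=O)CC(=O)CC(=O)Oc1cc(C)c(C(=O)Oc2cc(C)c(C(=O)OCc3ccccc3)c(OCc3ccccc3)c2)c(OCc2ccccc2)c1
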